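## Retrosynthetic overview

Chain numbering: C1 is the carbinol carbon, C7 is the alkene carbon bearing the guaiacyl ring.

1. Target ⇒ its bis-TBS ether (C1–O and the 4-hydroxyphenyl O). The last step is a global desilylation, and nothing else is masked.
2. C3–C4 cut: the 1,3-diketone ⇒ a β-silyloxy aldoketene (C1–C3) plus the phenoxide–enolate dianion of dehydrozingerone (C4–C7, E-alkene bought).
3. C1–C2 cut: the ketene ⇒ a light-driven Wolff 1,2-shift of a mandelic-type diazoketone, in which the carbinol carbon migrates with retention.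
4. Diazoketone ⇒ (R)-4-hydroxymandelic acid (carries the only stereocentre) plus CH2N2 (becomes C2).
5. No ring is formed. Both benzene rings arrive intact in the two starting materials.

Assumptions: the C4=C5 enol geometry in the SMILES is one drawing of a rapidly tautomerising 1,3-diketone, so only C1 (S) and the C6=C7 E-alkene are treated as settable and all diketones are written in the tautomer of the given string; (R)-4-hydroxymandelic acid is bought enantiopure; ethereal CH2N2 is a stock reagent distilled from commercial N-methyl-N-nitroso-p-toluenesulfonamide.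

Abbreviations: TBS = tert-butyldimethylsilyl, TES = triethylsilyl.

## Route

**Step 1**
Reactants: 1 (R)-4-hydroxymandelic acid
Product: 2 tert-butyldimethylsilyl (2R)-2-(TBS-oxy)-2-[4-(TBS-oxy)phenyl]acetate
Conditions: TBSCl (3.6 equiv), imidazole (7.5 equiv), DMF, 0 °C → rt, 16 h
Reagents that add atoms: tert-butyldimethylsilyl chloride, CC(C)(C)[Si](C)(C)Cl
Why: Imidazole-promoted O-silylation caps phenol, carbinol and carboxyl in one operation without breaking any bond at the stereocentre, and the silyl ester doubles as a latent acid chloride.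

**Step 2**
Reactants: 2 tris-TBS derivative of (R)-4-hydroxymandelic acid
Product: 4 (1R)-1-(TBS-oxy)-1-[4-(TBS-oxy)phenyl]-3-diazopropan-2-one, via acid chloride 3 (not isolated)
Conditions: (COCl)2 (1.2 equiv), DMF (cat.), CH2Cl2, 0 °C → rt, 2 h; concentrate; CH2N2 (3 equiv), Et2O, 0 °C, 2 h
Reagents that add atoms: diazomethane, C=[N+]=[N-]; oxalyl chloride, O=C(Cl)C(=O)Cl (chlorine of 3 only, no atom of it stays in 4)
Why: Vilsmeier-type chlorodesilylation turns the silyl ester into 3 without free HCl or amine base, and C-acylation of diazomethane (first half of the Arndt–Eistert sequence, the second equivalent taking up HCl) gives 4, so the acidic benzylic C–H never meets a base and the R centre is carried through unchanged.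

**Step 3**
Reactants: 4 (1R)-diazoketone; 5 dehydrozingerone, (3E)-4-(4-hydroxy-3-methoxyphenyl)but-3-en-2-one
Product: 8 (1S,6E)-1-(TBS-oxy)-1-[4-(TBS-oxy)phenyl]-5-hydroxy-7-(4-hydroxy-3-methoxyphenyl)hepta-4,6-dien-3-one (enol form of the 3,5-dione), via aldoketene 6 (not isolated), via dilithium dienolate 7 (not isolated)
Conditions: 4, hν (365 nm LED, FEP-coil flow reactor), THF (0.05 M), −20 °C, tR 10 min; outflow run directly into 7 [5 (1.25 equiv), LiN(SiMe3)2 (2.5 equiv), THF, −78 → −20 → −78 °C]; −78 °C, 1 h → −40 °C; AcOH (3 equiv), −78 °C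
Reagents that add atoms: LiN(SiMe3)2, [Li+].C[Si](C)(C)[N-][Si](C)(C)C (lithium of 7 only, no atom of it stays in 8)
Why: Proposed new method: direct excitation of the s-Z diazoketone expels N2 with a concerted 1,2-shift of the CH(OTBS)Ar group (Wolff rearrangement), which makes C1–C2 with retention so the bought centre is carried over unchanged (descriptor R→S only because the priority order changes), and since only 4 passes the lamp the E-alkene of 5 never sees light; the aldoketene 6, kept away from any protic trap, is then attacked at its sp carbon by the terminal enolate carbon of 7 through a lithium-bridged six-membered transition state to make C3–C4, and the first-formed enolate relaxes by proton shift to the inert lithium 1,3-diketonate, so one equivalent of enolate suffices and no strong base remains to trigger E1cB loss of silanolate, while the phenoxide site is far less nucleophilic, deactivates the enone towards self-Michael addition, and its ketene adduct (an aryl ester enolate) reverts on warming; the closest known reaction types are the photochemical Arndt–Eistert homologation with O–H or N–H traps, the ketene/enolate C-acylation behind the self-condensation of lithium ester enolates, and the C-acylation of phenoxide–enolate polyanions by acid chlorides, but joining a Wolff-derived ketene to a ketone enolate to give a 1,3-diketone directly has not been shown.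

**Step 4**
Reactants: 8 bis-TBS ether of the target
Product: 9 target, (1S,6E)-1,5-dihydroxy-7-(4-hydroxy-3-methoxyphenyl)-1-(4-hydroxyphenyl)hepta-4,6-dien-3-one
Conditions: HF·pyridine (10 equiv), pyridine, THF, 0 °C → rt; pH 7 phosphate buffer
Reagents that add atoms: none
Why: Fluoride-driven Si–O cleavage (silyl ether deprotection, driven by the strong Si–F bond) in a pyridine-buffered medium frees both hydroxyls while avoiding enolate conditions (E1cB dehydration, retro-aldol) and strong acid (p-quinone methide ionisation), so no bond at C1 is broken and it stays S.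

## Compound list

1 | (R)-4-hydroxymandelic acid, (2R)-2-hydroxy-2-(4-hydroxyphenyl)acetic acid | O[C@@H](C(=O)O)c1ccc(O)cc1 | starting material
2 | tert-butyldimethylsilyl (2R)-2-(TBS-oxy)-2-[4-(TBS-oxy)phenyl]acetate | CC(C)(C)[Si](C)(C)O[C@@H](C(=O)O[Si](C)(C)C(C)(C)C)c1ccc(O[Si](C)(C)C(C)(C)C)cc1 | intermediate
3 | (2R)-2-(TBS-oxy)-2-[4-(TBS-oxy)phenyl]acetyl chloride | CC(C)(C)[Si](C)(C)O[C@@H](C(=O)Cl)c1ccc(O[Si](C)(C)C(C)(C)C)cc1 | intermediate (not isolated)
4 | (1R)-1-(TBS-oxy)-1-[4-(TBS-oxy)phenyl]-3-diazopropan-2-one | CC(C)(C)[Si](C)(C)O[C@@H](C(=O)C=[N+]=[N-])c1ccc(O[Si](C)(C)C(C)(C)C)cc1 | intermediate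
5 | dehydrozingerone, (3E)-4-(4-hydroxy-3-methoxyphenyl)but-3-en-2-one | COc1cc(/C=C/C(C)=O)ccc1O | starting material
6 | (3S)-3-(TBS-oxy)-3-[4-(TBS-oxy)phenyl]prop-1-en-1-one (aldoketene) | CC(C)(C)[Si](C)(C)O[C@@H](C=C=O)c1ccc(O[Si](C)(C)C(C)(C)C)cc1 | intermediate (not isolated)
7 | dilithium 2-methoxy-4-[(1E)-3-oxidobuta-1,3-dien-1-yl]phenolate | COc1cc(/C=C/C(=C)[O-])ccc1[O-].[Li+].[Li+] | intermediate (not isolated)
8 | (1S,6E)-1-(TBS-oxy)-1-[4-(TBS-oxy)phenyl]-5-hydroxy-7-(4-hydroxy-3-methoxyphenyl)hepta-4,6-dien-3-one | COc1cc(/C=C/C(O)=C\C(=O)C[C@H](O[Si](C)(C)C(C)(C)C)c2ccc(O[Si](C)(C)C(C)(C)C)cc2)ccc1O | intermediate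
9 | (1S,6E)-1,5-dihydroxy-7-(4-hydroxy-3-methoxyphenyl)-1-(4-hydroxyphenyl)hepta-4,6-dien-3-one | COc1cc(/C=C/C(O)=C\C(=O)C[C@H](O)c2ccc(O)cc2)ccc1O | target

## Step count and risks

Total steps: 4. Longest linear sequence: 4 (1 → 2 → 4 → 8 → 9). Compound 5 enters as bought in step 3.

**Risk 1, step 3 (the proposed new reaction).**
- What may go wrong: ageing of 6 before capture (dimerisation, or a 1,3-silyloxy shift to a silyl cinnamate), O- instead of C-acylation, and E1cB loss of silanolate.
- The fallback uses known chemistry only. It sets out from 4 and 5 and comes back to the route at 9.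
- Compound 4 is irradiated (365 nm, THF) in the presence of pentafluorophenol. This is the classical heteroatom capture of 6, and it gives isolable pentafluorophenyl (3S)-3-(TBS-oxy)-3-[4-(TBS-oxy)phenyl]propanoate F1.
- Compound 5 is silylated (TBSCl, imidazole, DMF) to (3E)-4-[4-(TBS-oxy)-3-methoxyphenyl]but-3-en-2-one F2.
- The two are joined by soft-enolisation C-acylation (MgBr2·OEt2, iPr2NEt, CH2Cl2, rt) to the tris-TBS diketone (1S,6E)-1-(TBS-oxy)-1-[4-(TBS-oxy)phenyl]-5-hydroxy-7-[4-(TBS-oxy)-3-methoxyphenyl]hepta-4,6-dien-3-one F3.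
- F3 is desilylated under the conditions of step 4 to give 9.

**Risk 2, step 4.**
- What may go wrong: during the slow cleavage of the benzylic TBS ether the product may dehydrate to demethoxycurcumin, racemise through a p-quinone methide, or undergo retro-aldol cleavage.
- The fallback changes the masking set so that the last step needs no fluoride and only minutes of weak acid. It sets out from 1 and comes back at 9.
- Compound 1 is treated with TESCl/imidazole to give triethylsilyl (2R)-2-(TES-oxy)-2-[4-(TES-oxy)phenyl]acetate F4.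
- (COCl)2/cat. DMF then gives (2R)-2-(TES-oxy)-2-[4-(TES-oxy)phenyl]acetyl chloride F5.
- CH2N2 gives (1R)-1-(TES-oxy)-1-[4-(TES-oxy)phenyl]-3-diazopropan-2-one F6.
- Irradiation as in step 3 gives (3S)-3-(TES-oxy)-3-[4-(TES-oxy)phenyl]prop-1-en-1-one F7.
- Capture of F7 by 7 gives (1S,6E)-1-(TES-oxy)-1-[4-(TES-oxy)phenyl]-5-hydroxy-7-(4-hydroxy-3-methoxyphenyl)hepta-4,6-dien-3-one F8.
- F8 is unmasked with AcOH–THF–H2O at 0 °C to give 9.

**Risk 3, step 2.**
- What may go wrong: the α-aryl-α-silyloxy acid chloride may lose stereochemical purity through a ketene or enol, or adventitious HCl may strip the benzylic silyl ether or turn 4 into the chloroketone.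
- The fallback leaves the acid chloride manifold. It sets out from 2 and comes back at 4.
- The silyl ester alone is hydrolysed (AcOH–THF–H2O, rt, short) to (2R)-2-(TBS-oxy)-2-[4-(TBS-oxy)phenyl]acetic acid F9.
- F9 is activated at −20 °C with isobutyl chloroformate/N-methylmorpholine as the mixed anhydride (2R)-2-(TBS-oxy)-2-[4-(TBS-oxy)phenyl]acetic isobutyl carbonic anhydride F10.
- F10 acylates CH2N2 (Et2O, −20 → 0 °C) to give 4.
- The enantiomeric purity is checked by HPLC on a chiral phase at 4 in either variant.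

## Further compounds

F1 | step 3 | pentafluorophenyl (3S)-3-(TBS-oxy)-3-[4-(TBS-oxy)phenyl]propanoate | CC(C)(C)[Si](C)(C)O[C@@H](CC(=O)Oc1c(F)c(F)c(F)c(F)c1F)c1ccc(O[Si](C)(C)C(C)(C)C)cc1
F2 | step 3 | (3E)-4-[4-(TBS-oxy)-3-methoxyphenyl]but-3-en-2-one | COc1cc(/C=C/C(C)=O)ccc1O[Si](C)(C)C(C)(C)C
F3 | step 3 | (1S,6E)-1-(TBS-oxy)-1-[4-(TBS-oxy)phenyl]-5-hydroxy-7-[4-(TBS-oxy)-3-methoxyphenyl]hepta-4,6-dien-3-one | COc1cc(/C=C/C(O)=C\C(=O)C[C@H](O[Si](C)(C)C(C)(C)C)c2ccc(O[Si](C)(C)C(C)(C)C)cc2)ccc1O[Si](C)(C)C(C)(C)C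
F4 | step 4 | triethylsilyl (2R)-2-(TES-oxy)-2-[4-(TES-oxy)phenyl]acetate | CC[Si](CC)(CC)O[C@@H](C(=O)O[Si](CC)(CC)CC)c1ccc(O[Si](CC)(CC)CC)cc1
F5 | step 4 | (2R)-2-(TES-oxy)-2-[4-(TES-oxy)phenyl]acetyl chloride | CC[Si](CC)(CC)O[C@@H](C(=O)Cl)c1ccc(O[Si](CC)(CC)CC)cc1
F6 | step 4 | (1R)-1-(TES-oxy)-1-[4-(TES-oxy)phenyl]-3-diazopropan-2-one | CC[Si](CC)(CC)O[C@@H](C(=O)C=[N+]=[N-])c1ccc(O[Si](CC)(CC)CC)cc1
F7 | step 4 | (3S)-3-(TES-oxy)-3-[4-(TES-oxy)phenyl]prop-1-en-1-one | CC[Si](CC)(CC)O[C@@H](C=C=O)c1ccc(O[Si](CC)(CC)CC)cc1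
F8 | step 4 | (1S,6E)-1-(TES-oxy)-1-[4-(TES-oxy)phenyl]-5-hydroxy-7-(4-hydroxy-3-methoxyphenyl)hepta-4,6-dien-3-one | COc1cc(/C=C/C(O)=C\C(=O)C[C@H](O[Si](CC)(CC)CC)c2ccc(O[Si](CC)(CC)CC)cc2)ccc1O
F9 | step 2 | (2R)-2-(TBS-oxy)-2-[4-(TBS-oxy)phenyl]acetic acid | CC(C)(C)[Si](C)(C)O[C@@H](C(=O)O)c1ccc(O[Si](C)(C)C(C)(C)C)cc1
F10 | step 2 | (2R)-2-(TBS-oxy)-2-[4-(TBS-oxy)phenyl]acetic isobutyl carbonic anhydride | CC(C)(C)[Si](C)(C)O[C@@H](C(=O)OC(=O)OCC(C)C)c1ccc(O[Si](C)(C)C(C)(C)C)cc1
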